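## Structural features

The target (C22H20O5) is an isoflavone: a 4H-chromen-4-one (ring A fused to the pyranone ring C) with a methoxy group on C7, joined through the sp2–sp2 bond C3–C1' to ring B. Ring B carries a methoxy group on C2' and is fused across C3'–C4' to a 2,2-dimethyl-2H-pyran (ring D), with the pyran oxygen on C4' and the cis CH=CH unit on C3'. Seen as a substituent, rings B and D together are a 5-methoxy-2,2-dimethyl-2H-chromen-6-yl group. There is no stereocentre, so no stereocentres stand next to each other and nothing has to be controlled in that respect. Two parts are fragile: the electron-rich styrene-type alkene of ring D (strong acid, electrophilic oxidants, hydrogenation) and C2 of ring C, a vinylogous ester carbon that hydroxide or amines attack with ring opening. The difficulty is regiochemical: ring B must sit on C3 and not on C2, the C3–C1' bond is flanked by the C4 carbonyl and the 2'-methoxy group, and the pyran must be fused at C3' and not at C5'. Ring C is made of C4 and O1, which sit on adjacent carbons of ring A exactly like the formyl and hydroxyl groups of a salicylaldehyde, plus the two-carbon unit C3–C2, where C3 bears ring B and C2 only hydrogen. The key step exploits this: an aryl alkyne whose other terminus carries a removable silyl group maps onto C3–C2, and the formyl C–H and phenol O–H bonds of ring A deliver C3–C4 and O1–C2 in one operation.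

## Logic of the disconnections

**11 ⇒ 10.** The C2–H bond of 11 is replaced by a C2–Si bond. This does not simplify the skeleton; it puts a removable group on C2 that distinguishes the two ends of a C3–C2 alkyne, so the regiochemical problem of ring C becomes a question of where silicon goes. Trimethylsilyl is kept because it is large enough to steer an insertion and small enough to leave under mild fluoride. The forward step must cleave C–Si without opening ring C at C2 and without touching the alkene of ring D.

**10 ⇒ 8 + 9.** The cuts are C3–C4 and O1–C2, both in ring C. This divides the molecule at its centre into two pieces of similar size; 9 is purchased and already has the ring A methoxy group in place. The hindered C3–C1' bond is never formed by a coupling, because ring B arrives already attached to the future C3. The gain is one ring, two bonds and full convergence in a single step. The forward step must cleave the formyl C–H bond of 9, insert 8 with the aryl-bearing carbon toward the acyl carbon, keep the C–Si bond and ignore the ring D alkene.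

**8 ⇒ 6 (through 7).** The Si–C(sp) bond is cut first, leaving the acetylide 7, which is traced to the 1,1-dibromoalkene 6 by the reverse of a carbenoid 1,2-shift. Alkyne formation and silylation then share one flask and no terminal alkyne is isolated. The forward step needs halogen–lithium exchange to outrun ring lithiation, and a clean silyl quench at low temperature.

**6 ⇒ 5.** The C=C bond of the dibromoalkene is cut. The carbon that becomes C2 of 11 comes from a one-carbon reagent, and the formyl carbon of 5 becomes C3, already bonded to ring B. This reduces the problem to an aromatic aldehyde. The olefination must be near-neutral so that ring D is not exposed to acid.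

**5 ⇒ 4.** The O–CH3 bond of the methoxy group on ring B is cut. The free hydroxyl is needed one step earlier, where its hydrogen bond to the formyl group decides through which oxygen ring D closes, so methylation must follow ring D formation. The forward step must alkylate a chelated, less reactive phenol.

**4 ⇒ 1 + 2 (through 3).** The cuts are the C–C bond from ring B to the CH=CH unit and the O–CMe2 bond of ring D. Both components are purchased and ring D is formed in one operation. The forward step must attack the ring carbon between the two oxygens of 1 and close the oxatriene 3 through the oxygen that is not hydrogen-bonded, which gives the required angular fusion.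

## Other disconnections considered

**Alternative 1:** Ring D is built first on a non-aromatic six-membered ring and ring B is aromatized at the end.
- Cut and key step: Knoevenagel condensation of cyclohexane-1,3-dione A1 with 2, then 6π closure of the 1-oxatriene, would give 2,2-dimethyl-7,8-dihydro-2H-chromen-5(6H)-one A2. This forms the ring C–CH bond and the O–CMe2 bond.
- Continuation: the ketone of A2 marks the future C2' oxygen and its α-carbon the future C1'. An enolate α-arylation with 3-iodo-7-methoxy-4H-chromen-4-one A3 would give the ketone A4, followed by dehydrogenation of the carbocycle and O-methylation.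
- In its favour: A1 is symmetrical, so the fusion of the pyran cannot go wrong. On this point the alternative is better than the chosen plan, which relies on chelation control in step 1. A2 is one step from bulk chemicals.
- Against it: the C3–C1' bond would have to be made by a strongly basic enolate on A3, which is also a Michael acceptor at C2 and opens with base. The late dehydrogenation must remove two hydrogens from the carbocycle of A4 without oxidizing the unsaturated pyran.
- Comparison: both plans have one unproven event (chemoselectivity of the enolate coupling there, insertion regiochemistry here). In step count the alternative is about equal (five to six operations against six). The chosen plan is preferred because it never exposes the chromone to a strong base.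

**Alternative 2:** Ring B is assembled from acyclic pieces; the cuts are C1'–C2', C2'–C3' and C4'–C5'.
- Key step: photochemical Wolff rearrangement of the diazoketone A5 would give the vinylketene A7, which should add the siloxyalkyne A6 in a regioselective [2+2] reaction. The vinylcyclobutenone would open (4π), reclose (6π) and tautomerize to the phenol A8.
- In its favour: the pericyclic cascade places the chromonyl, hydroxyl, prenyl and siloxy groups on four adjacent carbons with regiocontrol set by the mechanism, and it never needs a coupling at the hindered C3–C1' bond. In regiochemical certainty it is equal to or better than a rhodium insertion whose sense rests on an extrapolation.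
- Against it: A8 is not the target. It needs O-methylation, cleavage of the silyl ether to A9 and a DDQ cyclodehydrogenation of the prenylphenol to close ring D. A5 and A6 each need several steps, including diazo transfer and the handling of a sensitive ynol ether. The chromone enone is a possible competitor in the photochemical step.
- Comparison: step economy is clearly worse (about ten operations against six) and the hazard profile is less favourable. The regiochemical argument is stronger, but the alternative is not chosen because it costs four extra operations and a diazoketone.

**Alternative 3:** The C3–C1' bond is cut and made intramolecularly through a temporary ester tether.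
- Key step: 7-methoxy-4-oxo-4H-chromene-2-carboxylic acid A10 would be esterified with 6-iodo-2,2-dimethyl-2H-chromen-5-ol A11 to give A12. Pd(OAc)2 (divalent palladium, reduced in the flask to zerovalent palladium) with PCy3 and a pivalate base would insert into the C–I bond and palladate the chromone C3–H by concerted metalation–deprotonation. Reductive elimination would form C3–C1' and close the six-membered lactone A13.
- In its favour: the tether fixes the site of arylation and overcomes the hindrance at the doubly ortho-substituted bond. In certainty of where ring B is attached, this is better than the chosen plan.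
- Against it: the carboxyl carbon is not part of the target. The lactone of A13 must be opened under base (a threat to ring C), the liberated phenol methylated, and the C2 carboxyl removed by a high-temperature decarboxylation that ring D tolerates poorly. A11 requires iodination of an electron-rich chromenol at one of two activated positions.
- Comparison: the C–H palladation is a well-understood ring closure, mechanistically equal to the chosen step. Step economy (about nine operations) and the mildness of the endgame favour the chosen plan, which needs a single fluoride desilylation after the key step.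

Key step: step 5

Assumption: rotation about C3–C1' is taken as free at room temperature, so the target has no stereogenic element and only alkene geometry is specified where it matters.

## Route

**Step 1**
Reactants: 1 2,4-dihydroxybenzaldehyde; 2 3-methylbut-2-enal
Product: 4 5-hydroxy-2,2-dimethyl-2H-chromene-6-carbaldehyde, via ortho-quinone methide 3 (not isolated)
Conditions: ethylenediammonium diacetate (20 mol %), xylene, 140 °C, Dean–Stark
Reagents that add atoms: none
Why: Amine-catalysed Knoevenagel-type condensation of 2 at the ring carbon between the two hydroxyls of 1 gives the 1-oxatriene 3, which closes by 6π oxa-electrocyclization (formal [3+3] chromene annulation, known for resorcinol aldehydes). The hydroxyl that is hydrogen-bonded to the formyl group stays out of the closure, so the pyran forms through the other oxygen and the fusion is angular.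

**Step 2**
Reactants: 4 5-hydroxy-2,2-dimethyl-2H-chromene-6-carbaldehyde
Product: 5 5-methoxy-2,2-dimethyl-2H-chromene-6-carbaldehyde
Conditions: MeI, K2CO3, DMF, 40 °C
Reagents that add atoms: iodomethane, CI
Why: Williamson O-methylation. The polar aprotic solvent and mild heating should overcome the lower reactivity of the chelated phenol, and no other nucleophilic site is present.

**Step 3**
Reactants: 5 5-methoxy-2,2-dimethyl-2H-chromene-6-carbaldehyde
Product: 6 6-(2,2-dibromoethenyl)-5-methoxy-2,2-dimethyl-2H-chromene
Conditions: CBr4, PPh3, Et3N, CH2Cl2, 0 °C
Reagents that add atoms: tetrabromomethane, BrC(Br)(Br)Br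
Why: First stage of the Corey–Fuchs homologation. The dibromomethylene ylide made in the flask olefinates the aryl aldehyde in a Wittig reaction, and Et3N keeps the medium free of HBr so that ring D is not hydrobrominated.

**Step 4**
Reactants: 6 6-(2,2-dibromoethenyl)-5-methoxy-2,2-dimethyl-2H-chromene
Product: 8 [(5-methoxy-2,2-dimethyl-2H-chromen-6-yl)ethynyl]trimethylsilane, via lithium acetylide 7 (not isolated)
Conditions: n-BuLi (2.1 equiv), THF, −78 °C → 0 °C; then Me3SiCl, −78 °C → rt
Reagents that add atoms: chlorotrimethylsilane, C[Si](C)(C)Cl
Why: Second stage of the Corey–Fuchs sequence. Bromine–lithium exchange, the carbenoid 1,2-shift (Fritsch–Buttenberg–Wiechell rearrangement) and deprotonation give acetylide 7, which is C-silylated in the same flask. At −78 °C the exchange should be much faster than lithiation of the ring.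

**Step 5**
Reactants: 8 [(5-methoxy-2,2-dimethyl-2H-chromen-6-yl)ethynyl]trimethylsilane; 9 2-hydroxy-4-methoxybenzaldehyde
Product: 10 7-methoxy-3-(5-methoxy-2,2-dimethyl-2H-chromen-6-yl)-2-(trimethylsilyl)-4H-chromen-4-one
Conditions: 9 (1.5 equiv), [Cp*RhCl2]2 (2.5 mol %), anhydrous Cu(OAc)2 (2.1 equiv), 4 Å MS, ClCH2CH2Cl, 90 °C, N2
Reagents that add atoms: none
Why: Cu(OAc)2 converts [Cp*RhCl2]2 into a Cp*Rh acetate of trivalent rhodium; the phenoxide of 9 binds, and acetate-assisted cleavage of the formyl C–H bond gives a five-membered acyl rhodacycle. 8 then inserts into the Rh–acyl bond to give a seven-membered oxarhodacycle, C–O reductive elimination forms O1–C2 and releases monovalent rhodium, and two Cu(OAc)2 (divalent copper) reoxidize it. The closest known reaction is the rhodium-catalysed oxidative annulation of salicylaldehydes with internal alkynes to 2,3-disubstituted chromones; that a silyl terminus ends up next to the ring oxygen is an extrapolation from Larock-type annulations of aryl(silyl)alkynes. Ring C closes as a formal [4+2] oxidative annulation, C3–C4 by migratory insertion and O1–C2 by reductive elimination from the seven-membered metallacycle, which is a contraction at the metal and not a Baldwin-type closure. No stereocentre is formed. The step needs regioselective insertion (aryl-bearing carbon to the acyl carbon, silyl-bearing carbon to rhodium), which the bulk of Me3Si and its stabilization of the adjacent C–Rh bond should secure. It needs selectivity for the alkyne over the ring D alkene, which the far higher insertion aptitude of alkynes and the hindered cis-disubstituted alkene secure. It needs the C–Si bond to survive, which is why silver salts, fluoride, water and protic solvent are left out.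

**Step 6**
Reactants: 10 7-methoxy-3-(5-methoxy-2,2-dimethyl-2H-chromen-6-yl)-2-(trimethylsilyl)-4H-chromen-4-one
Product: 11 7-methoxy-3-(5-methoxy-2,2-dimethyl-2H-chromen-6-yl)-4H-chromen-4-one
Conditions: Bu4NF·3H2O (1.2 equiv), THF, 0 °C → rt; aq. NH4Cl
Reagents that add atoms: none
Why: Fluoride protodesilylation of a vinylsilane on an oxygen-bearing sp2 carbon. Fluoride attacks silicon, and the incipient C2 carbanion, stabilized inductively by O1 and the vinylogous carbonyl, is protonated by the water of hydration. Low temperature and a near-stoichiometric charge limit nucleophilic attack at C2.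

## Compound list

1 | 2,4-dihydroxybenzaldehyde | O=Cc1ccc(O)cc1O | starting material
2 | 3-methylbut-2-enal | CC(C)=CC=O | starting material
3 | (3Z)-2-hydroxy-3-(3-methylbut-2-en-1-ylidene)-4-oxocyclohexa-1,5-diene-1-carbaldehyde (ortho-quinone methide, not isolated) | O=CC1=C(O)/C(=C/C=C(C)C)C(=O)C=C1 | intermediate
4 | 5-hydroxy-2,2-dimethyl-2H-chromene-6-carbaldehyde | O=Cc1ccc2OC(C)(C)C=Cc2c1O | intermediate
5 | 5-methoxy-2,2-dimethyl-2H-chromene-6-carbaldehyde | O=Cc1ccc2OC(C)(C)C=Cc2c1OC | intermediate
6 | 6-(2,2-dibromoethenyl)-5-methoxy-2,2-dimethyl-2H-chromene | BrC(Br)=Cc1ccc2OC(C)(C)C=Cc2c1OC | intermediate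
7 | [(5-methoxy-2,2-dimethyl-2H-chromen-6-yl)ethynyl]lithium (not isolated) | [Li]C#Cc1ccc2OC(C)(C)C=Cc2c1OC | intermediate
8 | [(5-methoxy-2,2-dimethyl-2H-chromen-6-yl)ethynyl]trimethylsilane | C[Si](C)(C)C#Cc1ccc2OC(C)(C)C=Cc2c1OC | intermediate
9 | 2-hydroxy-4-methoxybenzaldehyde | COc1ccc(C=O)c(O)c1 | starting material
10 | 7-methoxy-3-(5-methoxy-2,2-dimethyl-2H-chromen-6-yl)-2-(trimethylsilyl)-4H-chromen-4-one | COc1ccc2c(=O)c(-c3ccc4c(c3OC)C=CC(C)(C)O4)c([Si](C)(C)C)oc2c1 | intermediate
11 | 7-methoxy-3-(5-methoxy-2,2-dimethyl-2H-chromen-6-yl)-4H-chromen-4-one | COc1ccc2c(=O)c(-c3ccc4c(c3OC)C=CC(C)(C)O4)coc2c1 | target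

## Step count and least certain steps

Total steps: 6. Longest linear sequence: 6 steps (1 → 4 → 5 → 6 → 8 → 10 → 11); 9 is purchased and enters at step 5.

**Step 5 (key step).** The alkyne may insert in the opposite sense, because the aryl group also favours the carbon bound to rhodium and its ortho-methoxy group adds bulk on that side. The silyl group may be lost from the alkyne under acetate at 90 °C before insertion, followed by copper-mediated alkyne homocoupling. The acyl rhodium intermediate may decarbonylate. The fallback sets out from 5 and rejoins the route at 11, making the C3–C1' bond by an aryl shift in place of an insertion. Claisen–Schmidt condensation of 5 with commercial 1-(2-hydroxy-4-methoxyphenyl)ethan-1-one F1 (KOH, EtOH, rt) would give (2E)-1-(2-hydroxy-4-methoxyphenyl)-3-(5-methoxy-2,2-dimethyl-2H-chromen-6-yl)prop-2-en-1-one F2. Oxidative 1,2-aryl migration with one equivalent of Tl(NO3)3 (trivalent thallium) in MeOH/HC(OMe)3 at low temperature would give 1-(2-hydroxy-4-methoxyphenyl)-3,3-dimethoxy-2-(5-methoxy-2,2-dimethyl-2H-chromen-6-yl)propan-1-one F3. HCl in MeOH would then close ring C to 11. The electron-rich ring B is a good migrating group; the ring D alkene is the competing site for the oxidant, hence the strict stoichiometry.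

**Step 6.** Fluoride or hydroxide may attack C2 instead of silicon and open ring C, or C–Si cleavage may be slow because the carbanion at C2 is not conjugated. The fallback sets out from 10 and rejoins at 11, turning the ring opening to use. KOH in EtOH/H2O at reflux would open ring C and remove C2 together with silicon, giving 1-(2-hydroxy-4-methoxyphenyl)-2-(5-methoxy-2,2-dimethyl-2H-chromen-6-yl)ethan-1-one F4. Me2NCH(OMe)2 in toluene at 90 °C would then put C2 back through 3-(dimethylamino)-1-(2-hydroxy-4-methoxyphenyl)-2-(5-methoxy-2,2-dimethyl-2H-chromen-6-yl)prop-2-en-1-one F5, which cyclizes to 11.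

**Step 1.** Condensation may occur at the other free ring position, closure may go through the hydrogen-bonded hydroxyl, the enal may self-condense, or the formyl group may be tied up by the amine catalyst. The fallback sets out from 1 and rejoins at 4. Selective O-alkylation of the non-chelated hydroxyl with commercial 3-chloro-3-methylbut-1-yne F6 (K2CO3, KI, CuI cat., acetone, reflux) would give 2-hydroxy-4-[(2-methylbut-3-yn-2-yl)oxy]benzaldehyde F7. Heating in N,N-diethylaniline at 190 °C would bring about the aromatic propargyl Claisen rearrangement, a [1,5]-hydrogen shift and 6π closure to 4.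

**Step 4.** Excess n-BuLi may lithiate the ring, the acetylide may be butylated by the alkyl bromide formed in the exchange as the mixture warms, or the 1,2-shift may be incomplete. The fallback sets out from 5 and rejoins at 8, replacing steps 3 and 4. Dimethyl (1-diazo-2-oxopropyl)phosphonate with K2CO3 in MeOH at rt would give 6-ethynyl-5-methoxy-2,2-dimethyl-2H-chromene F8 through an alkylidene carbene. Deprotonation with EtMgBr in THF at 0 °C and a Me3SiCl quench would give 8 without any alkyllithium.

## Further compounds

F1 | step 5 | 1-(2-hydroxy-4-methoxyphenyl)ethan-1-one | CC(=O)c1ccc(OC)cc1O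
F2 | step 5 | (2E)-1-(2-hydroxy-4-methoxyphenyl)-3-(5-methoxy-2,2-dimethyl-2H-chromen-6-yl)prop-2-en-1-one | COc1ccc(C(=O)/C=C/c2ccc3OC(C)(C)C=Cc3c2OC)c(O)c1
F3 | step 5 | 1-(2-hydroxy-4-methoxyphenyl)-3,3-dimethoxy-2-(5-methoxy-2,2-dimethyl-2H-chromen-6-yl)propan-1-one (racemic) | COc1ccc(C(=O)C(C(OC)OC)c2ccc3OC(C)(C)C=Cc3c2OC)c(O)c1
F4 | step 6 | 1-(2-hydroxy-4-methoxyphenyl)-2-(5-methoxy-2,2-dimethyl-2H-chromen-6-yl)ethan-1-one | COc1ccc(C(=O)Cc2ccc3OC(C)(C)C=Cc3c2OC)c(O)c1
F5 | step 6 | 3-(dimethylamino)-1-(2-hydroxy-4-methoxyphenyl)-2-(5-methoxy-2,2-dimethyl-2H-chromen-6-yl)prop-2-en-1-one | COc1ccc(C(=O)C(=CN(C)C)c2ccc3OC(C)(C)C=Cc3c2OC)c(O)c1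
F6 | step 1 | 3-chloro-3-methylbut-1-yne | C#CC(C)(C)Cl
F7 | step 1 | 2-hydroxy-4-[(2-methylbut-3-yn-2-yl)oxy]benzaldehyde | C#CC(C)(C)Oc1ccc(C=O)c(O)c1
F8 | step 4 | 6-ethynyl-5-methoxy-2,2-dimethyl-2H-chromene | C#Cc1ccc2OC(C)(C)C=Cc2c1OC
A1 | alternative 1 | cyclohexane-1,3-dione | O=C1CCCC(=O)C1
A2 | alternative 1 | 2,2-dimethyl-7,8-dihydro-2H-chromen-5(6H)-one | CC1(C)C=CC2=C(CCCC2=O)O1
A3 | alternative 1 | 3-iodo-7-methoxy-4H-chromen-4-one | COc1ccc2c(=O)c(I)coc2c1
A4 | alternative 1 | 3-(2,2-dimethyl-5-oxo-5,6,7,8-tetrahydro-2H-chromen-6-yl)-7-methoxy-4H-chromen-4-one (racemic) | COc1ccc2c(=O)c(C3CCC4=C(C=CC(C)(C)O4)C3=O)coc2c1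
A5 | alternative 2 | (3E)-1-diazo-4-(7-methoxy-4-oxo-4H-chromen-3-yl)but-3-en-2-one | COc1ccc2c(=O)c(/C=C/C(=O)C=[N+]=[N-])coc2c1
A6 | alternative 2 | triisopropyl[(5-methylhex-4-en-1-yn-1-yl)oxy]silane | CC(C)=CCC#CO[Si](C(C)C)(C(C)C)C(C)C
A7 | alternative 2 | (3E)-4-(7-methoxy-4-oxo-4H-chromen-3-yl)buta-1,3-dien-1-one | COc1ccc2c(=O)c(/C=C/C=C=O)coc2c1
A8 | alternative 2 | 3-[2-hydroxy-3-(3-methylbut-2-enyl)-4-(triisopropylsilyloxy)phenyl]-7-methoxy-4H-chromen-4-one | COc1ccc2c(=O)c(-c3ccc(O[Si](C(C)C)(C(C)C)C(C)C)c(CC=C(C)C)c3O)coc2c1
A9 | alternative 2 | 3-[4-hydroxy-2-methoxy-3-(3-methylbut-2-enyl)phenyl]-7-methoxy-4H-chromen-4-one | COc1ccc2c(=O)c(-c3ccc(O)c(CC=C(C)C)c3OC)coc2c1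
A10 | alternative 3 | 7-methoxy-4-oxo-4H-chromene-2-carboxylic acid | COc1ccc2c(=O)cc(C(=O)O)oc2c1
A11 | alternative 3 | 6-iodo-2,2-dimethyl-2H-chromen-5-ol | Oc1c(I)ccc2OC(C)(C)C=Cc12
A12 | alternative 3 | 6-iodo-2,2-dimethyl-2H-chromen-5-yl 7-methoxy-4-oxo-4H-chromene-2-carboxylate | COc1ccc2c(=O)cc(C(=O)Oc3c(I)ccc4OC(C)(C)C=Cc34)oc2c1
A13 | alternative 3 | pentacyclic lactone linking the C2 carboxyl to the ring B C2' oxygen | COc1ccc2c(c1)oc1c(c2=O)-c2ccc3OC(C)(C)C=Cc3c2OC1=O
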